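Remark on the chemistry: read from the SMILES, the target is (2S,3S,5R,1'R), that is pentyl and acyloxy cis, the C5 chain trans to pentyl, and O1/C1'–OH threo; compound 5 is handled as a mixture of anomers because its C6 oxygen is removed in step 4.

## Structural features

The target is a 2,3,5-trisubstituted tetrahydrofuran (ring O1, C2, C3, C4, C5) with an n-pentyl chain on C2, a palmitoyloxy group on C3, an unsubstituted C4 and, on C5, a ten-carbon chain whose first carbon C1' is a secondary carbinol and whose far end is a vinyl group. C2 (S) and C3 (S) are adjacent and cis, C5 (R) and C1' (R) are adjacent and threo, the two pairs are separated by the C4 methylene, and the C5 chain is trans to pentyl across O1. The fragile functions are the secondary fatty ester (hydride, base, excess organometallic), the terminal alkene (hydrogenation, peracids, soft electrophiles) and the free alcohol, which must be told apart from the acylated C3 oxygen. Acyl migration between the two oxygens is not a serious threat, because they hang from opposite faces of the ring. The real difficulty is stereochemical: the 2,3-cis/2,5-trans pattern has to be relayed across C4 and O1, and C1' has to be set beside a ring oxygen without disturbing the ester. The structural handle is that C5 carries both O1 and the oxidised carbon C1': if O1 is moved from C5 to C1', the unit O1–C1'=C5 of a 3,4-dihydro-2H-pyran appears, in which C2 and C3 are already those of the target. The tetrahydrofuran can therefore be treated as a ring-contracted dihydropyran, and that dihydropyran as the oxidative ring-expansion product of a furyl carbinol.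

## Logic of the disconnections

18 ⇒ 15 + 17 (from 16). The C1'–C2' bond is cut. C1' is a carbinol beside the ring oxygen, hence the natural product of a carbonyl addition. The cut removes the nine-carbon chain together with the only alkene, which therefore never meets an electrophilic oxidant. The forward step must add to the formyl group of 15 faster than to its ester, use chelation by O1 to give the threo carbinol, and not epimerise C5.

15 ⇒ 14. No skeletal bond is cut; the formyl group is traced back to its dimethyl acetal. The acetal is what the contraction delivers in methanol, and it stores the epimerisable α-alkoxy aldehyde until needed. The forward hydrolysis must be acidic enough for an acetal flanked by an oxygen-bearing carbon yet leave the ester and C5 alone.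

14 ⇒ 12 (through 13). The O1–C5 bond is cut and O1 is reattached to C1', which becomes the oxygen-bearing carbon of an enol ether C5=C1'. This removes the C5 stereocentre and the acetal and leaves a six-membered ring with only the cis pair C2/C3. The C3 oxygen stays as the palmitate: it is the acyl group of 18, it is inert to the oxidant, and in the cis arrangement it takes the axial position from which it shields one face of C5. The forward step must deliver the electrophile to C5 on the face opposite to ester and pentyl, and must make O1, not methanol or a ring carbon, the group that bonds to C5.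

12 ⇒ 10 + 11. The C3–O bond is cut with inversion. A trans carbinol is what hydride reduction of the ring ketone supplies, so a displacement with inversion corrects the configuration and brings in the sixteen-carbon acid in one operation. The forward step is an SN2 reaction at a secondary carbon next to the branched C2, in the presence of an acid-labile enol ether.

10 ⇒ 7 (through 8 and 9). No bond is cut; the double bond is moved from C5=C6 (enol ether, pyran numbering) back to C4=C5 (allyl ether). The allyl ether descends directly from an enone, and migration toward oxygen is downhill. The migration is placed before the esterification on purpose: a metal hydride beside an allylic carboxylate can add the other way round and expel the carboxylate or form the enol ester. A transient silyl ether offers neither exit and also blocks the redox isomerisation of a free allylic alcohol to a ketone. The forward step must move the double bond only toward O1.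

7 ⇒ 6. The C3–H bond is cut: the carbinol comes from the enone. The demand is 1,2-selectivity and hydride delivery that places the hydroxyl trans to pentyl, which the later inversion turns into cis.

6 ⇒ 5. The C6–H bond is traced to C6–OH: the hemiacetal oxygen left by the ring expansion is removed by ionic reduction. Hydride must attack C6 of an oxocarbenium ion without touching the enone or epimerising C2.

5 ⇒ 4. O1–C6 is cut and C3 and C6 return to the two α-carbons of a furan ring. All ring atoms of 5 then come from 4, whose single stereocentre becomes C2. The forward oxidation must stop at the pyranone and keep the carbinol configuration.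

4 ⇒ 3. The carbinol C–H bond is cut. This is the only reagent-controlled stereocentre of the route, and it needs a catalyst that distinguishes furyl from pentyl.

3 ⇒ 1 + 2. The bond between the heteroaryl α-carbon and the acyl carbon is cut, leaving 1 and 2. The forward acylation must be mild enough for the acid-sensitive heterocycle.

## Other disconnections considered

Alternative 1: The cut removes O1–C2 together with the two bonds of a temporary lactone, so that C3, C5 and C1' are prepared on the open-chain diol A1, (3S,5R,6R)-6-(tert-butyldiphenylsilyloxy)pentadeca-1,14-diene-3,5-diol.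
- Forward step: PdCl2 with CuCl2 as reoxidant under CO would make the C5 hydroxyl add to the allylic alkene (5-exo oxypalladation, O1–C2). Carbon monoxide would insert into the C–Pd bond and the C3 hydroxyl would capture the acyl-palladium, giving the cis-fused lactone A2.
- In its favour: the 2,3-cis relationship is enforced by the ring fusion, C1' is in place before the ring is made, and the two secondary oxygens arrive differentiated. On the last two points the alternative is better than the chosen plan, which sets C1' by a late carbonyl addition next to an ester.
- Against it here: A1 holds three stereocentres that must be built on a flexible chain. Its second vinyl group is also a substrate for divalent palladium (Wacker-type oxidation, alkoxycarbonylation). The lactone carbon of A2 must still be turned into the pentyl chain (reduction, selective activation of the primary alcohol, copper-mediated propyl transfer) without hydrogenation, before acylation and desilylation.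
- Comparison: both plans close the ring through a C–O bond under substrate control, the palladium step creating C2 and the contraction creating C5. The alternative secures 2,3-cis more rigidly; the chosen plan needs one reagent-controlled centre against three. The alternative is expected to be clearly longer.

Alternative 2: The C2–pentyl and C3–O bonds are cut, leading back to the 2,3-dihydrofuran A3, (2R)-2-[(1R)-1-(4-methoxybenzyloxy)dec-9-enyl]-2,3-dihydrofuran.
- Forward step: dimethyldioxirane would epoxidise the enol ether on the face away from the C5 substituent to the anomeric epoxide A4. Al(n-C5H11)3 would then coordinate the epoxide oxygen and hand a pentyl group to C2 on the same face, giving alcohol A5 with pentyl and hydroxyl cis.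
- In its favour: C2 and C3 are set in one flask with the cis relationship dictated by the mechanism, and pentyl is introduced as such. The end game (acylation of the only free hydroxyl, oxidative removal of the 4-methoxybenzyl ether) is safer than an organometallic addition beside an ester; in that respect the alternative is better.
- Against it: A3 already contains C5 and C1', so the threo problem is only moved to the start. A4 is a strained anomeric epoxide of a furanoid ring and prone to ionise. The aluminium reagent has to be prepared and can transfer a β-hydride instead of pentyl. The oxidant must distinguish the enol ether from the chain alkene, which the rate difference should allow.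
- Comparison: facial control of the epoxidation comes from a substituent 1,3 to the reacting carbon on a nearly flat ring, so on stereocontrol by a remote group the two plans are equals. The step count would be comparable only if A3 is available in few steps; no gain is apparent.

Alternative 3: The ring is cut twice, at C4–C5 and O1–C2, into the aldehyde A6, (2R)-2-(benzyloxy)undec-10-enal, and the allylsilane A7, dimethyl[(3R)-oct-1-en-3-yl]phenylsilane.
- Forward step: with SnCl4 chelated between the formyl and benzyloxy oxygens of A6, the alkene terminus of A7 would attack the aldehyde anti to silicon. The silyl group would shift to C3 and the aldehyde oxygen would close on C2 with inversion, giving A8.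
- In its favour: this is the most convergent of the four plans. Two fragments of similar size are joined, two ring bonds and three ring stereocentres form in one step, and C1' is preset. In convergence it is better than the chosen, fully linear route.
- Against it: silicon ends trans to pentyl, so the C–Si bond must be oxidised with retention (Tamao–Fleming) and the alcohol inverted. The inversion can be merged with esterification by a Mitsunobu reaction with palmitic acid, as in the chosen plan, so there the two are equals. The oxidation of a dimethylphenylsilyl group, however, begins with electrophilic removal of the phenyl ring (protic acid, bromine, or Hg(OAc)2 with a peracid), which the terminal alkene is unlikely to tolerate. The benzyl ether cannot be removed by hydrogenolysis for the same reason, and Lewis-acidic or dissolving-metal methods endanger the ester. The 2,5-relationship in such annulations depends on the Lewis acid and on chelation, so the trans outcome is not assured, and enantioenriched A7 needs a synthesis of its own.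
- Comparison: the alternative could be shorter in its longest linear sequence but carries more protecting-group and chemoselectivity risk.

Key step: step 8

## Route

Step 1
Reactants: 1 furan; 2 hexanoic anhydride
Product: 3 1-(furan-2-yl)hexan-1-one
Conditions: BF3·OEt2 (cat.), 1 (excess), 0 °C → rt
Reagents that add atoms: none
Why: Friedel–Crafts acylation; furan reacts at its α-carbon, and a catalytic mild Lewis acid with the anhydride avoids the polymerisation that stronger acids cause.

Step 2
Reactants: 3 1-(furan-2-yl)hexan-1-one
Product: 4 (1S)-1-(furan-2-yl)hexan-1-ol
Conditions: RuCl(p-cymene)[(S,S)-TsDPEN] (1 mol %), HCO2H/Et3N (5:2), rt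
Reagents that add atoms: none
Why: Noyori asymmetric transfer hydrogenation; the furyl group takes the place of aryl in the CH/π-organised six-membered transition state, so the (S,S)-ligand delivers hydride to the face that gives the (S)-carbinol, the future C2.

Step 3
Reactants: 4 (1S)-1-(furan-2-yl)hexan-1-ol
Product: 5 (2S)-6-hydroxy-2-pentyl-2H-pyran-3(6H)-one (both anomers)
Conditions: NBS, NaHCO3, NaOAc, THF/H2O (4:1), 0 °C
Reagents that add atoms: water, O
Why: Achmatowicz rearrangement; bromonium-initiated hydration opens the furan to a cis-enedione whose aldehyde is captured by the carbinol oxygen, so the carbinol centre becomes C2 untouched and C6 is an inconsequential hemiacetal.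

Step 4
Reactants: 5 (2S)-6-hydroxy-2-pentyl-2H-pyran-3(6H)-one
Product: 6 (2S)-2-pentyl-2H-pyran-3(6H)-one
Conditions: Et3SiH, CF3CO2H, CH2Cl2, −40 → 0 °C
Reagents that add atoms: none
Why: Ionic hydrogenation of a lactol; acid ionises C6–OH to the cyclic oxocarbenium ion, which the silane reduces at C6, while the enone and the C2 centre are left alone at low temperature.

Step 5
Reactants: 6 (2S)-2-pentyl-2H-pyran-3(6H)-one
Product: 7 (2S,3R)-2-pentyl-3,6-dihydro-2H-pyran-3-ol
Conditions: NaBH4, CeCl3·7H2O, MeOH, −78 °C
Reagents that add atoms: none
Why: Luche reduction; the cerium-activated carbonyl is reduced 1,2, and hydride enters axially on the half-chair with pentyl pseudoequatorial, which should give the equatorial carbinol trans to pentyl (3R).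

Step 6
Reactants: 7 (2S,3R)-2-pentyl-3,6-dihydro-2H-pyran-3-ol
Product: 10 (2S,3R)-2-pentyl-3,4-dihydro-2H-pyran-3-ol, via allylic trimethylsilyl ether 8 (not isolated), via migrated trimethylsilyl ether 9 (not isolated)
Conditions: Me3SiCl, Et3N, CH2Cl2, 0 °C; filter, evaporate; RuClH(CO)(PPh3)3 (5 mol %), toluene, 80 °C; then K2CO3, MeOH, rt
Reagents that add atoms: none
Why: Silylation followed by ruthenium-hydride double-bond migration (hydrometalation/β-hydride elimination) of an allyl ether to the conjugated enol ether, a known transformation of 3-oxygenated 3,6-dihydro-2H-pyrans. The silyl ether prevents redox isomerisation to a ketone and is a poor β-leaving group; ruthenium should add at C5, remote from the branched C3, so β-hydride loss from C6 is favoured. Basic methanolysis then removes the silyl group without touching the acid-labile enol ether.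

Step 7
Reactants: 10 (2S,3R)-2-pentyl-3,4-dihydro-2H-pyran-3-ol; 11 palmitic acid
Product: 12 (2S,3S)-2-pentyl-3,4-dihydro-2H-pyran-3-yl palmitate
Conditions: PPh3, DIAD, THF, 0 °C → rt
Reagents that add atoms: none
Why: Mitsunobu esterification; palmitate displaces the alkoxyphosphonium ion in an SN2 process with inversion, so the trans carbinol gives the cis ester (3S), and the acyl group of the target is installed under neutral conditions that the enol ether tolerates.

Step 8
Reactants: 12 (2S,3S)-2-pentyl-3,4-dihydro-2H-pyran-3-yl palmitate
Product: 14 (2S,3S,5R)-5-(dimethoxymethyl)-2-pentyltetrahydrofuran-3-yl palmitate, via methoxy iodane adduct 13 (not isolated)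
Conditions: PhI(OH)OTs (1.1 equiv), MeOH/CH2Cl2 (1:1), 3 Å MS, −30 → 0 °C; NaHCO3
Reagents that add atoms: methanol, CO
Why: PhI(OH)OTs becomes PhI(OMe)OTs in methanol, and its electrophilic iodine adds to the β-carbon C5 of the enol ether while methanol caps the oxocarbenium carbon C1', giving adduct 13. In the half-chair of 12 the pentyl group is pseudoequatorial and the palmitate pseudoaxial, so the ester screens the face of C5 that is 1,3-syn to it and iodine should enter from the other face. In the chair of 13 that keeps pentyl equatorial the C5–I bond is then equatorial and antiperiplanar to the ring bond O1–C1'. O1 displaces iodobenzene from C5 from the rear while the O1–C1' bond breaks, a 1,2-shift through a bridged oxonium (formally a 3-exo-tet attack followed by fragmentation) that closes the tetrahydrofuran by contraction and forms the only new skeletal bond, O1–C5. The methoxy-stabilised cation at C1' is trapped by methanol as the dimethyl acetal. The new stereocentre C5 is fixed by the face of iodination and the inversion in the shift: iodine anti to pentyl and ester puts C1' trans to pentyl, that is 5R. The closest known chemistry is the oxidative contraction of glycals, cyclic enol ethers and cycloalkenes by trivalent iodine or trivalent thallium in methanol, the oxidative counterpart of the nitrous acid contraction of 2-amino-2-deoxypyranoses. The step needs iodination at C5 rather than C1' (set by the enol ether polarity), the anti face (set by the axial ester), and oxygen migration rather than methanol substitution or C3–C4 migration (set by the antiperiplanar ring oxygen and the stability of the alkoxycarbenium ion); the chain alkene is not yet present, so the reagent meets no second π bond.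

Step 9
Reactants: 14 (2S,3S,5R)-5-(dimethoxymethyl)-2-pentyltetrahydrofuran-3-yl palmitate
Product: 15 (2S,3S,5R)-5-formyl-2-pentyltetrahydrofuran-3-yl palmitate
Conditions: CF3CO2H/H2O (9:1), CH2Cl2, 0 °C → rt; toluene azeotrope, used crude
Reagents that add atoms: water, O
Why: Acid-catalysed acetal hydrolysis; the ester is inert to aqueous acid at this temperature and enolisation of the α-alkoxy aldehyde is slow in cold acid, so C5 should be retained.

Step 10
Reactants: 15 (2S,3S,5R)-5-formyl-2-pentyltetrahydrofuran-3-yl palmitate; 16 9-bromonon-1-ene
Product: 18 (2S,3S,5R)-5-[(1R)-1-hydroxydec-9-en-1-yl]-2-pentyltetrahydrofuran-3-yl palmitate, via non-8-en-1-ylmagnesium bromide 17 (not isolated)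
Conditions: 16, Mg, Et2O, reflux; then 15, MgBr2·OEt2, CH2Cl2, −78 °C; aq NH4Cl
Reagents that add atoms: none
Why: Grignard addition under Cram-chelate control; magnesium bridges the formyl oxygen and O1, the nucleophile attacks from the side of the C5 hydrogen, and the threo (1R) carbinol should result. At −78 °C the aldehyde reacts much faster than the hindered secondary ester, which sits on the opposite ring face and cannot join the chelate.

## Compound list

1 | furan | c1ccoc1 | starting material
2 | hexanoic anhydride | CCCCCC(=O)OC(=O)CCCCC | starting material
3 | 1-(furan-2-yl)hexan-1-one | CCCCCC(=O)c1ccco1 | intermediate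
4 | (1S)-1-(furan-2-yl)hexan-1-ol | CCCCC[C@H](O)c1ccco1 | intermediate
5 | (2S)-6-hydroxy-2-pentyl-2H-pyran-3(6H)-one (both anomers) | OC1C=CC(=O)[C@H](CCCCC)O1 | intermediate
6 | (2S)-2-pentyl-2H-pyran-3(6H)-one | C1C=CC(=O)[C@H](CCCCC)O1 | intermediate
7 | (2S,3R)-2-pentyl-3,6-dihydro-2H-pyran-3-ol | C1C=C[C@@H](O)[C@H](CCCCC)O1 | intermediate
8 | trimethyl{[(2S,3R)-2-pentyl-3,6-dihydro-2H-pyran-3-yl]oxy}silane | C1C=C[C@@H](O[Si](C)(C)C)[C@H](CCCCC)O1 | intermediate (not isolated)
9 | trimethyl{[(2S,3R)-2-pentyl-3,4-dihydro-2H-pyran-3-yl]oxy}silane | C1=CC[C@@H](O[Si](C)(C)C)[C@H](CCCCC)O1 | intermediate (not isolated)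
10 | (2S,3R)-2-pentyl-3,4-dihydro-2H-pyran-3-ol | C1=CC[C@@H](O)[C@H](CCCCC)O1 | intermediate
11 | palmitic acid | CCCCCCCCCCCCCCCC(=O)O | starting material
12 | (2S,3S)-2-pentyl-3,4-dihydro-2H-pyran-3-yl palmitate | C1=CC[C@H](OC(=O)CCCCCCCCCCCCCCC)[C@H](CCCCC)O1 | intermediate
13 | (2S,3S,5S)-6-methoxy-2-pentyl-5-[phenyl(tosyloxy)-λ3-iodanyl]tetrahydro-2H-pyran-3-yl palmitate (iodine trans to ester and pentyl; C6 left open) | COC1[C@@H](I(OS(=O)(=O)c2ccc(C)cc2)c2ccccc2)C[C@H](OC(=O)CCCCCCCCCCCCCCC)[C@H](CCCCC)O1 | intermediate (not isolated)
14 | (2S,3S,5R)-5-(dimethoxymethyl)-2-pentyltetrahydrofuran-3-yl palmitate | COC(OC)[C@H]1C[C@H](OC(=O)CCCCCCCCCCCCCCC)[C@H](CCCCC)O1 | intermediate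
15 | (2S,3S,5R)-5-formyl-2-pentyltetrahydrofuran-3-yl palmitate | O=C[C@H]1C[C@H](OC(=O)CCCCCCCCCCCCCCC)[C@H](CCCCC)O1 | intermediate
16 | 9-bromonon-1-ene | C=CCCCCCCCBr | starting material
17 | non-8-en-1-ylmagnesium bromide | C=CCCCCCCC[Mg]Br | intermediate (not isolated)
18 | (2S,3S,5R)-5-[(1R)-1-hydroxydec-9-en-1-yl]-2-pentyltetrahydrofuran-3-yl palmitate | C=CCCCCCCC[C@@H](O)[C@H]1C[C@H](OC(=O)CCCCCCCCCCCCCCC)[C@H](CCCCC)O1 | target

## Step count and least certain steps

Total step count: 10 (the formation of 17 is part of step 10). Longest linear sequence: 10 steps, from 1 and 2 to 18; 11 and 16 join in steps 7 and 10.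

Step 8 (key step). The most likely failures are insufficient discrimination between the two faces of C5, because the controlling ester is 1,3 to the reacting carbon, and diversion of 12 by acid-catalysed addition of methanol once TsOH is released, or capture of C5 by methanol without migration. Fallback, setting out from 12: the oxygen at C5 is introduced in a separate non-acidic step and the leaving group is made afterwards. Dimethyldioxirane (acetone/CH2Cl2, −40 °C) should epoxidise the enol ether anti to the axial ester to (2S,3S)-5,6-epoxy-2-pentyltetrahydro-2H-pyran-3-yl palmitate (oxirane trans to the ester) F1. Methanol opens it at the acetal carbon to (2S,3S,5S,6S)-5-hydroxy-6-methoxy-2-pentyltetrahydro-2H-pyran-3-yl palmitate F2, which can be purified and its configuration checked. Tf2O/pyridine then gives (2S,3S,5S,6S)-6-methoxy-2-pentyl-5-(trifluoromethylsulfonyloxy)tetrahydro-2H-pyran-3-yl palmitate F3. Warming F3 in methanol with 2,6-lutidine should trigger the same antiperiplanar shift of O1, the solvolytic contraction known for pyranoside 2-sulfonates with an equatorial leaving group, and returns to the route at 14.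

Step 6. The double bond may move the wrong way (toward C3, giving a silyl enol ether), or the silyl ether may be lost early, after which the free allylic alcohol is isomerised to a ketone; either consumes the C3 centre. Fallback, setting out from 5: the enol ether is made by elimination instead of migration and the cis carbinol by reagent-controlled reduction, which also bypasses steps 4, 5 and 7. HC(OMe)3 with catalytic BF3·OEt2 converts 5 into (2S)-6-methoxy-2-pentyl-2H-pyran-3(6H)-one F4. H2 over Pd/C gives (2S)-6-methoxy-2-pentyldihydro-2H-pyran-3(4H)-one F5. LiBH(s-Bu)3 at −78 °C attacks from the equatorial side to give (2S,3S)-6-methoxy-2-pentyltetrahydro-2H-pyran-3-ol F6. Palmitoyl chloride/pyridine/DMAP gives (2S,3S)-6-methoxy-2-pentyltetrahydro-2H-pyran-3-yl palmitate F7, and Me3SiOTf/i-Pr2NEt eliminates methanol from the mixed acetal to rejoin the route at 12.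

Step 7. Substitution by the weakly acidic fatty acid at a carbinol flanked by the pentyl-bearing carbon may be slow, so that elimination of the alkoxyphosphonium ion toward a conjugated dienyl ether, or acylation of the reduced azo reagent, competes. Fallback, setting out from 10: inversion and acylation are separated. A Mitsunobu reaction with the more acidic 4-nitrobenzoic acid gives (2S,3S)-2-pentyl-3,4-dihydro-2H-pyran-3-yl 4-nitrobenzoate F8. K2CO3 in methanol releases (2S,3S)-2-pentyl-3,4-dihydro-2H-pyran-3-ol F9, and palmitoyl chloride/pyridine/DMAP acylates it with retention, returning to the route at 12.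

Step 10. Chelation by a ring oxygen may be incomplete, so that the Felkin–Anh pathway leaks through to the erythro epimer; attack of excess reagent on the ester and enolisation of 15 are the other risks. Fallback, setting out from 15: the addition is run for conversion only (one equivalent of 17, −78 °C), so that 18 is accompanied by (2S,3S,5R)-5-[(1S)-1-hydroxydec-9-en-1-yl]-2-pentyltetrahydrofuran-3-yl palmitate F10. Dess–Martin periodinane oxidises both to (2S,3S,5R)-5-(dec-9-enoyl)-2-pentyltetrahydrofuran-3-yl palmitate F11. LiBH(s-Bu)3 at −78 °C, which does not chelate and leaves the ester alone at that temperature, should reduce F11 under Felkin–Anh control to the threo carbinol, returning at 18.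

## Further compounds

F1 | step 8 | (2S,3S)-5,6-epoxy-2-pentyltetrahydro-2H-pyran-3-yl palmitate (oxirane trans to the ester) | [C@@H]12[C@@H](O1)C[C@H](OC(=O)CCCCCCCCCCCCCCC)[C@H](CCCCC)O2
F2 | step 8 | (2S,3S,5S,6S)-5-hydroxy-6-methoxy-2-pentyltetrahydro-2H-pyran-3-yl palmitate | CO[C@@H]1[C@@H](O)C[C@H](OC(=O)CCCCCCCCCCCCCCC)[C@H](CCCCC)O1
F3 | step 8 | (2S,3S,5S,6S)-6-methoxy-2-pentyl-5-(trifluoromethylsulfonyloxy)tetrahydro-2H-pyran-3-yl palmitate | CO[C@@H]1[C@@H](OS(=O)(=O)C(F)(F)F)C[C@H](OC(=O)CCCCCCCCCCCCCCC)[C@H](CCCCC)O1
F4 | step 6 | (2S)-6-methoxy-2-pentyl-2H-pyran-3(6H)-one (both anomers) | COC1C=CC(=O)[C@H](CCCCC)O1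
F5 | step 6 | (2S)-6-methoxy-2-pentyldihydro-2H-pyran-3(4H)-one (both anomers) | COC1CCC(=O)[C@H](CCCCC)O1
F6 | step 6 | (2S,3S)-6-methoxy-2-pentyltetrahydro-2H-pyran-3-ol (both anomers) | COC1CC[C@H](O)[C@H](CCCCC)O1
F7 | step 6 | (2S,3S)-6-methoxy-2-pentyltetrahydro-2H-pyran-3-yl palmitate (both anomers) | COC1CC[C@H](OC(=O)CCCCCCCCCCCCCCC)[C@H](CCCCC)O1
F8 | step 7 | (2S,3S)-2-pentyl-3,4-dihydro-2H-pyran-3-yl 4-nitrobenzoate | C1=CC[C@H](OC(=O)c2ccc(cc2)[N+](=O)[O-])[C@H](CCCCC)O1
F9 | step 7 | (2S,3S)-2-pentyl-3,4-dihydro-2H-pyran-3-ol | C1=CC[C@H](O)[C@H](CCCCC)O1
F10 | step 10 | (2S,3S,5R)-5-[(1S)-1-hydroxydec-9-en-1-yl]-2-pentyltetrahydrofuran-3-yl palmitate | C=CCCCCCCC[C@H](O)[C@H]1C[C@H](OC(=O)CCCCCCCCCCCCCCC)[C@H](CCCCC)O1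
F11 | step 10 | (2S,3S,5R)-5-(dec-9-enoyl)-2-pentyltetrahydrofuran-3-yl palmitate | C=CCCCCCCCC(=O)[C@H]1C[C@H](OC(=O)CCCCCCCCCCCCCCC)[C@H](CCCCC)O1
A1 | alternative 1 | (3S,5R,6R)-6-(tert-butyldiphenylsilyloxy)pentadeca-1,14-diene-3,5-diol | C=CCCCCCCC[C@@H](O[Si](c1ccccc1)(c1ccccc1)C(C)(C)C)[C@H](O)C[C@H](O)C=C
A2 | alternative 1 | (3aS,5R,6aS)-5-[(1R)-1-(tert-butyldiphenylsilyloxy)dec-9-en-1-yl]tetrahydrofuro[3,2-b]furan-2(3H)-one | C=CCCCCCCC[C@@H](O[Si](c3ccccc3)(c3ccccc3)C(C)(C)C)[C@H]1C[C@H](OC2=O)[C@H](C2)O1
A3 | alternative 2 | (2R)-2-[(1R)-1-(4-methoxybenzyloxy)dec-9-en-1-yl]-2,3-dihydrofuran | C=CCCCCCCC[C@@H](OCc1ccc(OC)cc1)[C@H]1CC=CO1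
A4 | alternative 2 | 2,3-epoxide of A3 on the face opposite the side chain (cis-fused 2,6-dioxabicyclo[3.1.0]hexane) | C=CCCCCCCC[C@@H](OCc1ccc(OC)cc1)[C@H]1C[C@@H]2O[C@@H]2O1
A5 | alternative 2 | (2S,3S,5R)-5-[(1R)-1-(4-methoxybenzyloxy)dec-9-en-1-yl]-2-pentyltetrahydrofuran-3-ol | C=CCCCCCCC[C@@H](OCc2ccc(OC)cc2)[C@H]1C[C@H](O)[C@H](CCCCC)O1
A6 | alternative 3 | (2R)-2-(benzyloxy)undec-10-enal | C=CCCCCCCC[C@@H](OCc1ccccc1)C=O
A7 | alternative 3 | dimethyl[(3R)-oct-1-en-3-yl]phenylsilane | C=C[C@@H](CCCCC)[Si](C)(C)c1ccccc1
A8 | alternative 3 | (2S,3R,5R)-5-[(1R)-1-(benzyloxy)dec-9-en-1-yl]-3-[dimethyl(phenyl)silyl]-2-pentyltetrahydrofuran | C=CCCCCCCC[C@@H](OCc2ccccc2)[C@H]1C[C@@H]([Si](C)(C)c2ccccc2)[C@H](CCCCC)O1
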